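## Retrosynthetic overview

1. Target 27 ⇐ ester cleavage of 26 ⇐ thermal conrotatory 4π opening of the cis-fused bicyclo[6.2.0]deca-2,9-diene 25 (ring 8 → 10). The enabling feature: in the ten-membered ring the acrylate carbon and the quaternary carbon are linked by CH=CH–CH=CH with Z,E geometry. The two inner CH carbons are therefore made as the double bond of a cyclobutene whose two sp3 carbons (the future diene termini) are the fusion atoms of an eight-membered ring.
2. 25 ⇐ β-keto ester 20 (enol triflate, DIBAL-H, Ac2O, Pd/CO) ⇐ enamine–propiolate two-carbon expansion of bicyclo[4.2.0]oct-7-en-2-one 14 (ring 6 → 8).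
3. 14 ⇐ sp3–sp2 Negishi coupling with 3-bromofuran ⇐ enone–acetylene [2+2] photocycloaddition on cyclohexenone 9.
4. 9 ⇐ Saegusa oxidation, Appel bromination, hydroboration, Wittig ⇐ catalytic enantioselective Diels–Alder reaction of tiglic aldehyde 3 with siloxydiene 2, which sets both stereocentres.
5. Ring order: cyclohexene (Diels–Alder) → cyclobutene ([2+2]) → eight-membered ring → ten-membered ring (cyclobutene consumed).

Key step: step 15

Remark 1: the (S)-oxazaborolidinium catalyst is assumed, from its formyl C–H···O binding model for 2-substituted enals, to leave the Cα-Re face of 3 open; if the sense is the opposite, the (R)-catalyst is used.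

Remark 2: 11 and all later bicyclic compounds are drawn as the cis-fused isomer with the cyclobutene on the face opposite the two methyl groups; the other cis-fused isomer, if formed, passes through the same steps to the same 26, because both fusion stereocentres vanish in step 15.

## Route

Step 1
Reactants: 1 but-3-en-2-one
Product: 2 2-(triisopropylsilyloxy)buta-1,3-diene
Conditions: iPr3SiOTf, Et3N, Et2O, 0 → 20 °C
Reagents that add atoms: triisopropylsilyl trifluoromethanesulfonate, CC(C)[Si](C(C)C)(C(C)C)OS(=O)(=O)C(F)(F)F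
Why: Soft enolisation of the enone (silyl dienol ether formation) gives the 2-siloxydiene, and the bulky silyl group keeps the diene and the later enol ether intact through acidic and basic steps.

Step 2
Reactants: 2 2-(triisopropylsilyloxy)buta-1,3-diene; 3 (E)-2-methylbut-2-enal
Product: 4 (1R,6R)-1,6-dimethyl-4-(triisopropylsilyloxy)cyclohex-3-ene-1-carbaldehyde
Conditions: (S)-o-tolyl-CBS-oxazaborolidine (20 mol%), Tf2NH (16 mol%), CH2Cl2, −78 → −40 °C
Reagents that add atoms: none
Why: Catalytic enantioselective Diels–Alder reaction of an α-substituted enal under chiral oxazaborolidinium activation; the CH2 terminus next to the siloxy carbon bonds to the β-carbon (para rule), the E geometry of the dienophile is transferred suprafacially so that the two methyl groups end up cis, and the catalyst selects the Cα-Re face, which fixes the quaternary and the tertiary stereocentre together.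

Step 3
Reactants: 4 (1R,6R)-1,6-dimethyl-4-(triisopropylsilyloxy)cyclohex-3-ene-1-carbaldehyde
Product: 5 {[(4S,5R)-4-ethenyl-4,5-dimethylcyclohex-1-en-1-yl]oxy}triisopropylsilane
Conditions: Ph3PCH3Br, KOtBu, THF, 0 → 20 °C
Reagents that add atoms: methyltriphenylphosphonium bromide, C[P+](c1ccccc1)(c1ccccc1)c1ccccc1.[Br-]
Why: Wittig methylenation of a non-enolisable neopentyl aldehyde, so no stereocentre can epimerise and the silyl enol ether is inert to the ylide.

Step 4
Reactants: 5 {[(4S,5R)-4-ethenyl-4,5-dimethylcyclohex-1-en-1-yl]oxy}triisopropylsilane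
Product: 7 2-[(1S,6R)-1,6-dimethyl-4-(triisopropylsilyloxy)cyclohex-3-en-1-yl]ethan-1-ol, via alkylborane 6 (not isolated)
Conditions: 9-BBN, THF, 0 → 20 °C; then NaOH, H2O2, 0 °C
Reagents that add atoms: hydrogen peroxide, OO
Why: Anti-Markovnikov hydroboration–oxidation; 9-BBN takes the terminal vinyl group and leaves the trisubstituted silyl enol ether, which also survives cold alkaline peroxide.

Step 5
Reactants: 7 2-[(1S,6R)-1,6-dimethyl-4-(triisopropylsilyloxy)cyclohex-3-en-1-yl]ethan-1-ol
Product: 8 {[(4S,5R)-4-(2-bromoethyl)-4,5-dimethylcyclohex-1-en-1-yl]oxy}triisopropylsilane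
Conditions: CBr4, PPh3, 2,6-lutidine, CH2Cl2, 0 °C
Reagents that add atoms: carbon tetrabromide, BrC(Br)(Br)Br
Why: Appel bromination of an unhindered primary alcohol under buffered conditions that spare the enol ether; the bromide is the photostable handle for the later furan coupling.

Step 6
Reactants: 8 {[(4S,5R)-4-(2-bromoethyl)-4,5-dimethylcyclohex-1-en-1-yl]oxy}triisopropylsilane
Product: 9 (4S,5R)-4-(2-bromoethyl)-4,5-dimethylcyclohex-2-en-1-one
Conditions: Pd(OAc)2 (1.1 equiv), DMSO/MeCN, 20 → 40 °C
Reagents that add atoms: none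
Why: Saegusa–Ito oxidation; the regiodefined enol ether from the cycloaddition gives the palladium enolate and β-hydride elimination places the enone double bond on the side of the quaternary carbon, with the alkyl bromide untouched.

Step 7
Reactants: 9 (4S,5R)-4-(2-bromoethyl)-4,5-dimethylcyclohex-2-en-1-one; 10 acetylene
Product: 11 (1S,4R,5S,6R)-5-(2-bromoethyl)-4,5-dimethylbicyclo[4.2.0]oct-7-en-2-one
Conditions: hν (Hg lamp, uranium-glass filter, λ > 330 nm), CH2Cl2 saturated with acetylene, −60 °C, stopped before full conversion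
Reagents that add atoms: none
Why: Enone–alkyne [2+2] photocycloaddition through the triplet enone and a 1,4-biradical gives only the cis-fused cyclobutene (a trans-fused bicyclo[4.2.0]octene is too strained); the two new fusion stereocentres are expected to form anti to the methyl-bearing face but are erased in step 15, and the furan is deliberately still absent because it would trap the excited enone intramolecularly.

Step 8
Reactants: 11 (1S,4R,5S,6R)-5-(2-bromoethyl)-4,5-dimethylbicyclo[4.2.0]oct-7-en-2-one; 12 3-bromofuran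
Product: 14 (1S,4R,5S,6R)-5-[2-(furan-3-yl)ethyl]-4,5-dimethylbicyclo[4.2.0]oct-7-en-2-one, via alkylzinc bromide 13 (not isolated)
Conditions: Zn dust, I2 (5 mol%), DMA, 70 °C; then 12, Pd(OAc)2 (3 mol%), SPhos (6 mol%), THF/DMA, 40 °C
Reagents that add atoms: none
Why: Negishi sp3–sp2 cross-coupling; zinc insertion and coupling are non-basic, so the ketone is tolerated and the cyclobutene double bond is not moved into conjugation, as an aqueous-base Suzuki variant might do.

Step 9
Reactants: 14 (1S,4R,5S,6R)-5-[2-(furan-3-yl)ethyl]-4,5-dimethylbicyclo[4.2.0]oct-7-en-2-one; 15 methyl propiolate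
Product: 19 methyl (1S,6R,7S,8R)-7-[2-(furan-3-yl)ethyl]-6,7-dimethyl-2-oxobicyclo[6.2.0]deca-3,9-diene-3-carboxylate, via enamine 16 (not isolated), via aminocyclobutene 17 (not isolated), via dienamine 18 (not isolated)
Conditions: pyrrolidine (5 equiv), 4 Å MS, PhH, 80 °C, evaporate; 15, Et2O, 0 → 35 °C; AcOH/NaOAc/H2O, 20 °C
Reagents that add atoms: water, O
Why: Enamine–alkynoate two-carbon ring expansion: the enamine on the methylene side adds through its β-carbon to the propiolate, the zwitterion closes to a 2-aminocyclobutene ester, and its push–pull 4π opening cleaves the former enamine C–C bond and enlarges the six- to the eight-membered ring; buffered hydrolysis gives the alkylidene β-keto ester, and acid-free enamine formation avoids acid-induced acyl-shift rearrangement of the cyclobutenyl ketone.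

Step 10
Reactants: 19 methyl (1S,6R,7S,8R)-7-[2-(furan-3-yl)ethyl]-6,7-dimethyl-2-oxobicyclo[6.2.0]deca-3,9-diene-3-carboxylate
Product: 20 methyl (1S,6R,7S,8R)-7-[2-(furan-3-yl)ethyl]-6,7-dimethyl-2-oxobicyclo[6.2.0]dec-9-ene-3-carboxylate
Conditions: Hantzsch ester (1.2 equiv), SiO2, CH2Cl2, 20 °C, dark
Reagents that add atoms: none
Why: Conjugate transfer hydrogenation of a doubly activated alkylidene β-keto ester; hydride goes to the β-carbon while the cyclobutene and furan are untouched, the new α-centre is enolisable and irrelevant, and room temperature is kept because the acyl-substituted cyclobutene is the intermediate most prone to premature opening.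

Step 11
Reactants: 20 methyl (1S,6R,7S,8R)-7-[2-(furan-3-yl)ethyl]-6,7-dimethyl-2-oxobicyclo[6.2.0]dec-9-ene-3-carboxylate
Product: 22 methyl (1S,6R,7S,8R)-7-[2-(furan-3-yl)ethyl]-6,7-dimethyl-2-(trifluoromethanesulfonyloxy)bicyclo[6.2.0]deca-2,9-diene-3-carboxylate, via sodium enolate 21 (not isolated)
Conditions: NaH, THF, 0 °C; PhNTf2, 0 → 20 °C
Reagents that add atoms: N-phenylbis(trifluoromethanesulfonimide), O=S(=O)(N(c1ccccc1)S(=O)(=O)C(F)(F)F)C(F)(F)F
Why: O-Triflation of the chelated β-keto ester enolate gives the cyclic enol triflate regiospecifically, with triflate and ester cis on the ring double bond.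

Step 12
Reactants: 22 methyl (1S,6R,7S,8R)-7-[2-(furan-3-yl)ethyl]-6,7-dimethyl-2-(trifluoromethanesulfonyloxy)bicyclo[6.2.0]deca-2,9-diene-3-carboxylate
Product: 23 (1S,6R,7S,8R)-7-[2-(furan-3-yl)ethyl]-3-(hydroxymethyl)-6,7-dimethylbicyclo[6.2.0]deca-2,9-dien-2-yl trifluoromethanesulfonate
Conditions: DIBAL-H (2.5 equiv), CH2Cl2, −78 °C; Rochelle salt
Reagents that add atoms: none
Why: DIBAL-H reduction of the conjugated ester to the allylic alcohol; the vinyl triflate is stable to the hydride at −78 °C.

Step 13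
Reactants: 23 (1S,6R,7S,8R)-7-[2-(furan-3-yl)ethyl]-3-(hydroxymethyl)-6,7-dimethylbicyclo[6.2.0]deca-2,9-dien-2-yl trifluoromethanesulfonate
Product: 24 {(1S,6R,7S,8R)-7-[2-(furan-3-yl)ethyl]-6,7-dimethyl-2-(trifluoromethanesulfonyloxy)bicyclo[6.2.0]deca-2,9-dien-3-yl}methyl acetate
Conditions: Ac2O, pyridine, DMAP (cat.), CH2Cl2, 0 °C
Reagents that add atoms: acetic anhydride, CC(=O)OC(C)=O
Why: Acylation of the primary allylic alcohol before the carboxyl group exists, so the Z-hydroxy acid or ester that would lactonise to a butenolide is never formed.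

Step 14
Reactants: 24 {(1S,6R,7S,8R)-7-[2-(furan-3-yl)ethyl]-6,7-dimethyl-2-(trifluoromethanesulfonyloxy)bicyclo[6.2.0]deca-2,9-dien-3-yl}methyl acetate
Product: 25 2-(trimethylsilyl)ethyl (1S,6R,7S,8R)-3-(acetoxymethyl)-7-[2-(furan-3-yl)ethyl]-6,7-dimethylbicyclo[6.2.0]deca-2,9-diene-2-carboxylate
Conditions: Pd(OAc)2 (5 mol%), dppf (6 mol%), Et3N, CO (1 atm), Me3SiCH2CH2OH (5 equiv), DMF, 50 °C
Reagents that add atoms: carbon monoxide, [C-]#[O+]; 2-(trimethylsilyl)ethanol, C[Si](C)(C)CCO
Why: Palladium-catalysed alkoxycarbonylation of the vinyl triflate (oxidative addition, CO insertion, alcoholysis) installs the carboxyl carbon; the acetate on the tetrasubstituted alkene ionises only slowly and 50 °C is below the opening temperature of the alkenyl-substituted cyclobutene.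

Step 15
Reactants: 25 2-(trimethylsilyl)ethyl (1S,6R,7S,8R)-3-(acetoxymethyl)-7-[2-(furan-3-yl)ethyl]-6,7-dimethylbicyclo[6.2.0]deca-2,9-diene-2-carboxylate
Product: 26 2-(trimethylsilyl)ethyl (1(10)Z,2Z,4E,6S,7R)-10-(acetoxymethyl)-6-[2-(furan-3-yl)ethyl]-6,7-dimethylcyclodeca-1(10),2,4-triene-1-carboxylate
Conditions: PhMe (degassed, 0.01 M, BHT, base-washed glass), 100–110 °C
Reagents that add atoms: none
Why: Thermal conrotatory 4π-electrocyclic ring opening: the fusion σ bond shared by the cyclobutene and the eight-membered ring breaks, the cyclobutene π bond becomes the central single bond of a new diene, and the eight-membered ring grows by two atoms while the cyclobutene strain is released. The closest known reaction is the opening of cis-bicyclo[6.2.0]dec-9-ene to (1E,3Z)-cyclodeca-1,3-diene and, in general, of cis-3,4-disubstituted cyclobutenes to (E,Z)-dienes. No ring is closed and no stereocentre is formed; the two fusion stereocentres are erased, so both cis-fused diastereomers of 25 converge on one product, while the quaternary and the methyl-bearing centres are spectators. Conrotation of a cis-fused cyclobutene must give one E and one Z double bond, and torquoselectivity decides which: the fully substituted carbon turns outward (E olefin next to the quaternary centre) and the sp2 acrylate carbon turns inward (Z olefin), inward rotation of a tert-alkyl group being sterically prohibitive. The step needs this sense of rotation and must stop at the triene; the bulk of the quaternary carbon should secure the first, and conjugation of the breaking bond with the acrylate should lower the barrier enough that about 100 °C suffices, which is expected to be below the onset of 6π closure at the hindered, tetrasubstituted triene terminus.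

Step 16
Reactants: 26 2-(trimethylsilyl)ethyl (1(10)Z,2Z,4E,6S,7R)-10-(acetoxymethyl)-6-[2-(furan-3-yl)ethyl]-6,7-dimethylcyclodeca-1(10),2,4-triene-1-carboxylate
Product: 27 (1(10)Z,2Z,4E,6S,7R)-10-(acetoxymethyl)-6-[2-(furan-3-yl)ethyl]-6,7-dimethylcyclodeca-1(10),2,4-triene-1-carboxylic acid
Conditions: TASF, DMF, 0 → 20 °C; aq. NH4Cl
Reagents that add atoms: none
Why: Fluoride-induced β-elimination of the 2-(trimethylsilyl)ethyl ester frees the carboxylate near 0 °C without touching the allylic acetate, the furan or the triene, and a mildly acidic work-up avoids lactonisation.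

## Compound list

1 | but-3-en-2-one (methyl vinyl ketone) | C=CC(C)=O | starting material
2 | 2-(triisopropylsilyloxy)buta-1,3-diene | C=CC(=C)O[Si](C(C)C)(C(C)C)C(C)C | intermediate
3 | (E)-2-methylbut-2-enal (tiglic aldehyde) | C/C=C(C)/C=O | starting material
4 | (1R,6R)-1,6-dimethyl-4-(triisopropylsilyloxy)cyclohex-3-ene-1-carbaldehyde (methyl groups cis) | CC(C)[Si](OC1=CC[C@@](C)(C=O)[C@H](C)C1)(C(C)C)C(C)C | intermediate
5 | {[(4S,5R)-4-ethenyl-4,5-dimethylcyclohex-1-en-1-yl]oxy}triisopropylsilane | CC(C)[Si](OC1=CC[C@@](C)(C=C)[C@H](C)C1)(C(C)C)C(C)C | intermediate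
6 | 9-{2-[(1R,6R)-1,6-dimethyl-4-(triisopropylsilyloxy)cyclohex-3-en-1-yl]ethyl}-9-borabicyclo[3.3.1]nonane (same spatial arrangement as 5) | CC(C)[Si](OC1=CC[C@@](C)(CCB2C3CCCC2CCC3)[C@H](C)C1)(C(C)C)C(C)C | intermediate
7 | 2-[(1S,6R)-1,6-dimethyl-4-(triisopropylsilyloxy)cyclohex-3-en-1-yl]ethan-1-ol | CC(C)[Si](OC1=CC[C@@](C)(CCO)[C@H](C)C1)(C(C)C)C(C)C | intermediate
8 | {[(4S,5R)-4-(2-bromoethyl)-4,5-dimethylcyclohex-1-en-1-yl]oxy}triisopropylsilane | CC(C)[Si](OC1=CC[C@@](C)(CCBr)[C@H](C)C1)(C(C)C)C(C)C | intermediate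
9 | (4S,5R)-4-(2-bromoethyl)-4,5-dimethylcyclohex-2-en-1-one | O=C1C=C[C@@](C)(CCBr)[C@H](C)C1 | intermediate
10 | acetylene (ethyne) | C#C | starting material
11 | (1S,4R,5S,6R)-5-(2-bromoethyl)-4,5-dimethylbicyclo[4.2.0]oct-7-en-2-one (cis-fused) | O=C1C[C@@H](C)[C@](C)(CCBr)[C@@H]2C=C[C@H]12 | intermediate
12 | 3-bromofuran | Brc1ccoc1 | starting material
13 | {2-[(1S,4R,5S,6R)-4,5-dimethyl-2-oxobicyclo[4.2.0]oct-7-en-5-yl]ethyl}zinc bromide | O=C1C[C@@H](C)[C@](C)(CC[Zn]Br)[C@@H]2C=C[C@H]12 | intermediate
14 | (1S,4R,5S,6R)-5-[2-(furan-3-yl)ethyl]-4,5-dimethylbicyclo[4.2.0]oct-7-en-2-one | O=C1C[C@@H](C)[C@](C)(CCc3ccoc3)[C@@H]2C=C[C@H]12 | intermediate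
15 | methyl propiolate (methyl prop-2-ynoate) | C#CC(=O)OC | starting material
16 | 1-{(1S,4R,5S,6R)-5-[2-(furan-3-yl)ethyl]-4,5-dimethylbicyclo[4.2.0]octa-2,7-dien-2-yl}pyrrolidine | C1(N2CCCC2)=C[C@@H](C)[C@](C)(CCc3ccoc3)[C@@H]4C=C[C@H]14 | intermediate
17 | tricyclic [2+2] adduct of 16 and 15: 2-aminocyclobutene ester fused across the former enamine double bond, pyrrolidinyl on the fusion carbon (drawn with the new ring anti to the neighbouring methyl) | COC(=O)C1=C[C@@H]2[C@@H](C)[C@](C)(CCc3ccoc3)[C@@H]4C=C[C@@H]4[C@]12N5CCCC5 | intermediate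
18 | methyl (1S,6R,7S,8R)-7-[2-(furan-3-yl)ethyl]-6,7-dimethyl-2-(pyrrolidin-1-yl)bicyclo[6.2.0]deca-2,4,9-triene-3-carboxylate | COC(=O)/C1=C(N2CCCC2)/[C@H]3C=C[C@H]3[C@@](C)(CCc4ccoc4)[C@H](C)/C=C\1 | intermediate
19 | methyl (1S,6R,7S,8R)-7-[2-(furan-3-yl)ethyl]-6,7-dimethyl-2-oxobicyclo[6.2.0]deca-3,9-diene-3-carboxylate (C3=C4 cis within the ring) | COC(=O)/C1=C/C[C@@H](C)[C@](C)(CCc2ccoc2)[C@@H]3C=C[C@@H]3C1=O | intermediate
20 | methyl (1S,6R,7S,8R)-7-[2-(furan-3-yl)ethyl]-6,7-dimethyl-2-oxobicyclo[6.2.0]dec-9-ene-3-carboxylate (C-3 epimers and enol in equilibrium) | COC(=O)C1CC[C@@H](C)[C@](C)(CCc2ccoc2)[C@@H]3C=C[C@@H]3C1=O | intermediate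
21 | sodium enolate of 20 | [Na+].COC(=O)/C1=C([O-])/[C@H]2C=C[C@H]2[C@@](C)(CCc3ccoc3)[C@H](C)CC1 | intermediate
22 | methyl (1S,6R,7S,8R)-7-[2-(furan-3-yl)ethyl]-6,7-dimethyl-2-(trifluoromethanesulfonyloxy)bicyclo[6.2.0]deca-2,9-diene-3-carboxylate | COC(=O)/C1=C(OS(=O)(=O)C(F)(F)F)/[C@H]2C=C[C@H]2[C@@](C)(CCc3ccoc3)[C@H](C)CC1 | intermediate
23 | (1S,6R,7S,8R)-7-[2-(furan-3-yl)ethyl]-3-(hydroxymethyl)-6,7-dimethylbicyclo[6.2.0]deca-2,9-dien-2-yl trifluoromethanesulfonate | OC/C1=C(OS(=O)(=O)C(F)(F)F)/[C@H]2C=C[C@H]2[C@@](C)(CCc3ccoc3)[C@H](C)CC1 | intermediate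
24 | {(1S,6R,7S,8R)-7-[2-(furan-3-yl)ethyl]-6,7-dimethyl-2-(trifluoromethanesulfonyloxy)bicyclo[6.2.0]deca-2,9-dien-3-yl}methyl acetate | CC(=O)OC/C1=C(OS(=O)(=O)C(F)(F)F)/[C@H]2C=C[C@H]2[C@@](C)(CCc3ccoc3)[C@H](C)CC1 | intermediate
25 | 2-(trimethylsilyl)ethyl (1S,6R,7S,8R)-3-(acetoxymethyl)-7-[2-(furan-3-yl)ethyl]-6,7-dimethylbicyclo[6.2.0]deca-2,9-diene-2-carboxylate (cis-fused) | CC(=O)OC/C1=C(C(=O)OCC[Si](C)(C)C)/[C@H]2C=C[C@H]2[C@@](C)(CCc3ccoc3)[C@H](C)CC1 | intermediate
26 | 2-(trimethylsilyl)ethyl (1(10)Z,2Z,4E,6S,7R)-10-(acetoxymethyl)-6-[2-(furan-3-yl)ethyl]-6,7-dimethylcyclodeca-1(10),2,4-triene-1-carboxylate | CC(=O)OC/C1=C(C(=O)OCC[Si](C)(C)C)/C=C\C=C\[C@@](C)(CCc2ccoc2)[C@H](C)CC1 | intermediate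
27 | (1(10)Z,2Z,4E,6S,7R)-10-(acetoxymethyl)-6-[2-(furan-3-yl)ethyl]-6,7-dimethylcyclodeca-1(10),2,4-triene-1-carboxylic acid | CC(=O)OC/C1=C(C(=O)O)/C=C\C=C\[C@@](C)(CCc2ccoc2)[C@H](C)CC1 | target

## Step count and risks

Total step count: 16. Longest linear sequence: 16 steps (fully linear from 1).

Steps most likely to fail:

Step 15. What may go wrong: the triene may not survive the temperature the opening needs (transannular 6π electrocyclisation or a 1,7-hydrogen shift of the product, or thermal loss of acetic acid), or the opening may be too slow below that limit. Fallback: the ring expansion is moved to the β-keto ester 20, where the fusion carbon carries an acyl group; acyl-substituted cyclobutenes are known to open at lower temperature with the acyl group turning inward, which is the same sense. Setting out from 20, warming to 45–60 °C (ZnI2 if needed) should give the ten-membered (3Z,5E)-dienone keto ester F1. This is converted at once into its enol triflate F2 (NaH, PhNTf2), reduced to the allylic alcohol F3 (DIBAL-H, −78 °C), acetylated to F4, and alkoxycarbonylated at 25–40 °C (Pd(OAc)2, dppf, CO, Me3SiCH2CH2OH) to come back to the route at 26. No triene is then heated above 40 °C.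

Step 7. What may go wrong: poor conversion because of the low concentration of acetylene, consumption of the product by secondary photochemistry of its β,γ-unsaturated ketone (1,3-acyl shift), or lumiketone rearrangement of the 4,4-disubstituted enone. Fallback: setting out from 9, [2+2] photocycloaddition with (E)-1,2-dichloroethene as cosolvent gives the dichlorocyclobutane F5 (mixture at the chlorinated carbons), which is saturated and does not absorb above 330 nm. Reductive 1,2-elimination with activated zinc (EtOH, reflux), which leaves the primary bromide alone, then comes back to the route at 11.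

Step 9. What may go wrong: enamine formation toward the fusion carbon (conjugation with the cyclobutene), or open-chain Michael addition without cyclobutene closure, so that the ring is not enlarged. Fallback: setting out from 14, kinetic deprotonation on the methylene side and silylation (LDA, Me3SiCl, THF, −78 °C) give the trimethylsilyl enol ether F6. Lewis-acid-catalysed [2+2] cycloaddition with methyl propiolate (Tf2NH 2 mol% or ZrCl4, CH2Cl2, −78 °C) gives the 2-siloxycyclobutene ester F7. Fluoride (TBAF, THF, 0 °C) releases the cyclobutenolate, which fragments at the fusion bond (retro-aldol type) and comes back to the route at 19.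

Further compounds
F1 | step 15 | methyl (3Z,5E,7S,8R)-7-[2-(furan-3-yl)ethyl]-7,8-dimethyl-2-oxocyclodeca-3,5-diene-1-carboxylate (C-1 epimers and enol) | COC(=O)C1C(=O)/C=C\C=C\[C@@](C)(CCc2ccoc2)[C@H](C)CC1
F2 | step 15 | methyl (1Z,3Z,5E,7S,8R)-7-[2-(furan-3-yl)ethyl]-7,8-dimethyl-2-(trifluoromethanesulfonyloxy)cyclodeca-1,3,5-triene-1-carboxylate | COC(=O)/C1=C(OS(=O)(=O)C(F)(F)F)/C=C\C=C\[C@@](C)(CCc2ccoc2)[C@H](C)CC1
F3 | step 15 | allylic alcohol from F2: ten-membered (Z,Z,E)-trienyl triflate with CH2OH in place of CO2Me | OC/C1=C(OS(=O)(=O)C(F)(F)F)/C=C\C=C\[C@@](C)(CCc2ccoc2)[C@H](C)CC1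
F4 | step 15 | acetate of F3: ten-membered (Z,Z,E)-trienyl triflate with CH2OAc | CC(=O)OC/C1=C(OS(=O)(=O)C(F)(F)F)/C=C\C=C\[C@@](C)(CCc2ccoc2)[C@H](C)CC1
F5 | step 7 | (1S,4R,5S,6R)-5-(2-bromoethyl)-7,8-dichloro-4,5-dimethylbicyclo[4.2.0]octan-2-one (fusion descriptors as in 11; mixture at C-7 and C-8) | O=C1C[C@@H](C)[C@](C)(CCBr)[C@@H]2C(Cl)C(Cl)[C@H]12
F6 | step 9 | {[(1S,4R,5S,6R)-5-[2-(furan-3-yl)ethyl]-4,5-dimethylbicyclo[4.2.0]octa-2,7-dien-2-yl]oxy}trimethylsilane | C[Si](C)(C)OC1=C[C@@H](C)[C@](C)(CCc2ccoc2)[C@@H]3C=C[C@H]13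
F7 | step 9 | tricyclic [2+2] adduct of F6 and methyl propiolate: 2-(trimethylsilyloxy)cyclobutene ester fused across the former enol ether double bond | COC(=O)C1=C[C@@H]2[C@@H](C)[C@](C)(CCc3ccoc3)[C@@H]4C=C[C@@H]4[C@]12O[Si](C)(C)C
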